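**Retrosynthetic overview**

1. The benzotropolone is cut last. Its seven-membered ring (C5 carbonyl, C6 hydroxyl, flavan on C7, hydrogens on C8 and C9) is the oxidative cross-coupling product of the catechol ring of (−)-epicatechin 3-O-gallate and the 2,3,4-trihydroxyphenyl ring of an unnatural flavan-3-ol, with one pyrogallol carbon lost as CO2, as in theaflavin formation in tea.
2. That flavan-3-ol is cut through ring C at two bonds, aryl C8a–O1 and aryl C4a–C4. This gives 3,5-bis(benzyloxy)benzyne and a 1-aryl-2-(benzyloxy)-3-chloropropan-1-ol.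
3. Enabling feature: in ring A the ether oxygen O1 and the methylene C4 sit on neighbouring carbons (C8a, C4a), C4a has the oxygenated C5 beside it, and O1 and C4 are joined through C2–C3. A 3-alkoxyaryne therefore takes the C2 alkoxide at the carbon remote from the alkoxy group and hands its carbanion, at the carbon next to that group, to C4.
4. The chloro alcohol comes from an Evans syn glycolate aldol on 2,3,4-tris(benzyloxy)benzaldehyde (sets C2 and C3), reduction and chlorination; the aryne precursor comes from 3,5-bis(benzyloxy)phenol.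
5. Ring order: rings A and B are bought as arenes, ring C is closed in the key step, and the seven-membered tropolone ring with its benzo fusion is formed last.

Key step: step 8

Remark on the chemistry: in the target the flavan on the seven-membered ring stands on the carbon next to the ring C–OH (not one carbon further on, as in the tea theaflavins), so the pyrogallol partner must be the 2,3,4-trihydroxyphenyl flavan-3-ol and not epigallocatechin; (−)-epicatechin 3-O-gallate is assumed to be bought.

**Step 1**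
Reactants: 1 2,3,4-trihydroxybenzaldehyde
Product: 2 2,3,4-tris(benzyloxy)benzaldehyde
Conditions: BnBr (3.6 equiv), K2CO3, DMF, 60 °C
Reagents that add atoms: benzyl bromide, BrCc1ccccc1
Why: Williamson ether synthesis on all three phenols (the hydrogen-bonded 2-hydroxyl needs the excess of benzyl bromide and warming); no stereocentre is involved.

**Step 2**
Reactants: 3 (S)-4-benzyl-1,3-oxazolidin-2-one; 4 (benzyloxy)acetyl chloride
Product: 6 (S)-4-benzyl-3-[(benzyloxy)acetyl]-1,3-oxazolidin-2-one, via lithium oxazolidinide 5 (not isolated)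
Conditions: n-BuLi, THF, −78 °C; then 4, −78 → 0 °C
Reagents that add atoms: none
Why: N-acylation of the lithiated oxazolidinone with the acid chloride is the standard loading of an Evans auxiliary and does not touch its stereocentre.

**Step 3**
Reactants: 6 (S)-4-benzyl-3-[(benzyloxy)acetyl]-1,3-oxazolidin-2-one; 2 2,3,4-tris(benzyloxy)benzaldehyde
Product: 9 (S)-4-benzyl-3-{(2S,3R)-2-(benzyloxy)-3-hydroxy-3-[2,3,4-tris(benzyloxy)phenyl]propanoyl}-1,3-oxazolidin-2-one, via boron enolate 7 (not isolated), via boron aldolate 8 (not isolated)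
Conditions: Bu2BOTf, Et3N, CH2Cl2, −78 → 0 °C; then 2, −78 → 0 °C; then pH 7 buffer, MeOH, H2O2, 0 °C
Reagents that add atoms: none
Why: Evans syn glycolate aldol, in which the (Z)-boron enolate 7 reacts through a closed chair (Zimmerman–Traxler) transition state with one enolate face shielded by the benzyl group of the auxiliary, which sets both new centres (C2 S with OBn, C3 R carbinol) in the syn relationship that becomes the 2,3-cis pair of the flavan.

**Step 4**
Reactants: 9 (S)-4-benzyl-3-{(2S,3R)-2-(benzyloxy)-3-hydroxy-3-[2,3,4-tris(benzyloxy)phenyl]propanoyl}-1,3-oxazolidin-2-one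
Product: 10 (1R,2R)-2-(benzyloxy)-1-[2,3,4-tris(benzyloxy)phenyl]propane-1,3-diol
Conditions: LiBH4, THF, MeOH (1 equiv), 0 °C
Reagents that add atoms: none
Why: LiBH4 cleaves the N-acyl oxazolidinone reductively to the primary alcohol and releases the auxiliary for re-use, without epimerising either centre.

**Step 5**
Reactants: 10 (1R,2R)-2-(benzyloxy)-1-[2,3,4-tris(benzyloxy)phenyl]propane-1,3-diol
Product: 12 (1R,2S)-2-(benzyloxy)-3-chloro-1-[2,3,4-tris(benzyloxy)phenyl]propan-1-ol, via primary tosylate 11 (not isolated)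
Conditions: TsCl (1.1 equiv), Et3N, Me3N·HCl (cat.), CH2Cl2, 0 °C; then LiCl, DMF, 55 °C (CH2Cl2 distilled off)
Reagents that add atoms: lithium chloride, [Li+].[Cl-] (the chlorine of 12); 4-toluenesulfonyl chloride, Cc1ccc(cc1)S(Cl)(=O)=O (leaves atoms only in intermediate 11)
Why: sulfonylation picks the unhindered primary hydroxyl over the hindered benzylic secondary one and chloride then displaces the primary tosylate by SN2 (Finkelstein-type exchange), so neither stereocentre is touched (the descriptor at C2 becomes S only because CH2Cl now outranks the carbinol carbon).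

**Step 6**
Reactants: 13 3,5-bis(benzyloxy)phenol
Product: 14 3,5-bis(benzyloxy)-2-bromophenol
Conditions: NBS (1.0 equiv), i-Pr2NH (10 mol%), CH2Cl2, −78 → −40 °C
Reagents that add atoms: N-bromosuccinimide, O=C1CCC(=O)N1Br
Why: electrophilic aromatic bromination in which the amine–NBS reagent is delivered by hydrogen bonding to the free phenol and so enters ortho to OH rather than between the two benzyloxy groups, with low temperature and one equivalent limiting polybromination.

**Step 7**
Reactants: 14 3,5-bis(benzyloxy)-2-bromophenol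
Product: 17 3,5-bis(benzyloxy)-2-(trimethylsilyl)phenyl trifluoromethanesulfonate, via silyl ether 15 (not isolated), via lithium phenolate 16 (not isolated)
Conditions: HMDS, THF, 65 °C, then evaporation; n-BuLi, THF, −100 → −78 °C; Tf2O, −78 → 0 °C
Reagents that add atoms: hexamethyldisilazane, C[Si](C)(C)N[Si](C)(C)C; trifluoromethanesulfonic anhydride, O=S(=O)(OS(=O)(=O)C(F)(F)F)C(F)(F)F
Why: standard route to a 2-(trimethylsilyl)aryl triflate, in which O-silylation gives 15, bromine–lithium exchange triggers a 1,3 O→C silyl shift (retro-Brook rearrangement) to phenolate 16 and O-triflation follows, the exchange at −100 °C being faster than deprotonation of the benzyl ethers.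

**Step 8**
Reactants: 12 (1R,2S)-2-(benzyloxy)-3-chloro-1-[2,3,4-tris(benzyloxy)phenyl]propan-1-ol; 17 3,5-bis(benzyloxy)-2-(trimethylsilyl)phenyl trifluoromethanesulfonate
Product: 21 (2R,3R)-3,5,7-tris(benzyloxy)-2-[2,3,4-tris(benzyloxy)phenyl]-3,4-dihydro-2H-chromene, via sodium alkoxide 18 (not isolated), via aryne 19 (not isolated), via aryl anion 20 (not isolated)
Conditions: NaH (1.1 equiv), THF, 0 °C; then 17 (1.6 equiv), KF, 18-crown-6, THF, 0 → 25 °C (40 °C if ring closure lags)
Reagents that add atoms: none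
Why: Proposed new method: alkoxide 18 adds to aryne 19 at C1, the aryne carbon remote from the 3-benzyloxy group (the inductively withdrawing oxygen on C3 makes C1 the electrophilic end of the distorted triple bond and lets the negative charge grow on C2 between two oxygenated carbons), which forms the aryl C8a–O1 bond and puts the carbanion of 20 on the future C4a; that carbanion then displaces the primary chloride at C4 in a 6-exo-tet SN2 reaction that closes ring C and forms the aryl C4a–C4 bond. The closest known reaction types are fluoride-triggered additions of O-, N- and S-nucleophiles to arynes with capture of the aryl anion by a tethered ester, ketone or Michael acceptor (xanthone-, acridone- and indoline-forming annulations) and, for the second bond alone, the Parham cyclisation of an ortho-metalated aryl ether onto an alkyl halide; an aliphatic alkoxide paired with an alkyl chloride in one aryne annulation has not been shown. No stereocentre is created: C2 and C3 are those of 12 and no bond at either is broken, so the syn arrangement of the aldol becomes the 2,3-cis (2R,3R) pair of the chromane. Regioselectivity is secured by the 3-benzyloxy group of 19 as described, and the 5-benzyloxy group, meta to C1, does not oppose it. Chemoselectivity rests on the leaving group and the protecting group: a hindered secondary alkoxide closes an oxetane on a primary chloride (4-exo-tet) only slowly at or below room temperature whereas the far more nucleophilic aryl anion closes the six-membered ring, and the benzyl ether on O3 can neither migrate to O1 nor form an epoxide as a silyl ether or a free hydroxyl would. Protonation of 20 before ring closure is suppressed by pre-forming the alkoxide with NaH (H2 leaves the flask), by an ether solvent without acidic C–H bonds and by anhydrous KF/18-crown-6 in place of hydrated or tetraalkylammonium fluoride.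

**Step 9**
Reactants: 21 (2R,3R)-3,5,7-tris(benzyloxy)-2-[2,3,4-tris(benzyloxy)phenyl]-3,4-dihydro-2H-chromene
Product: 22 (2R,3R)-2-(2,3,4-trihydroxyphenyl)-3,4-dihydro-2H-chromene-3,5,7-triol
Conditions: H2 (1 atm), Pd(OH)2/C, THF/MeOH, 20 °C; filtration under argon
Reagents that add atoms: none
Why: hydrogenolysis of the five aryl benzyl ethers and of the O3 alkyl benzyl ether at ambient pressure and short contact time should leave the benzylic C2–O1 bond and both stereocentres intact.

**Step 10**
Reactants: 22 (2R,3R)-2-(2,3,4-trihydroxyphenyl)-3,4-dihydro-2H-chromene-3,5,7-triol; 23 (−)-epicatechin 3-O-gallate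
Product: 25 (2R,3R)-5,7-dihydroxy-2-{3,4,6-trihydroxy-5-oxo-7-[(2R,3R)-3,5,7-trihydroxy-3,4-dihydro-2H-chromen-2-yl]-5H-benzo[7]annulen-1-yl}-3,4-dihydro-2H-chromen-3-yl 3,4,5-trihydroxybenzoate, via ortho-quinone 24 (not isolated)
Conditions: horseradish peroxidase (enzyme class: peroxidase, EC 1.11.1.7), H2O2 (3 equiv, in portions), acetone/pH 5 citrate–phosphate buffer (1:10), 25 °C
Reagents that add atoms: none
Why: peroxidase-mediated oxidative cross-coupling of a catechol with a pyrogallol to a benzotropolone (the reaction by which theaflavins form), in which the catechol ring of 23 is oxidised to quinone 24, the ring-B carbon of 22 ortho to its 4'-hydroxyl (C5') adds to 24 in Michael fashion, after re-oxidation the neighbouring quinone-ring carbon adds to the middle oxygenated carbon (C3') of the pyrogallol ring and the outer oxygenated carbon C4' leaves as CO2, so that C2' becomes the tropolone C–OH and C1', which carries the flavan, ends up next to it as in 25; no stereocentre is touched.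

**Compound list**

1 | 2,3,4-trihydroxybenzaldehyde | O=Cc1ccc(O)c(O)c1O | starting material
2 | 2,3,4-tris(benzyloxy)benzaldehyde | O=Cc1ccc(OCc2ccccc2)c(OCc2ccccc2)c1OCc1ccccc1 | intermediate
3 | (S)-4-benzyl-1,3-oxazolidin-2-one | O=C1N[C@@H](Cc2ccccc2)CO1 | starting material
4 | (benzyloxy)acetyl chloride | O=C(Cl)COCc1ccccc1 | starting material
5 | N-lithio-(S)-4-benzyl-1,3-oxazolidin-2-one | [Li]N1[C@@H](Cc2ccccc2)COC1=O | intermediate (not isolated)
6 | (S)-4-benzyl-3-[(benzyloxy)acetyl]-1,3-oxazolidin-2-one | O=C(COCc1ccccc1)N1[C@@H](Cc2ccccc2)COC1=O | intermediate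
7 | (Z)-dibutylboron enolate of 6 | CCCCB(CCCC)O/C(=C\OCc1ccccc1)N1[C@@H](Cc2ccccc2)COC1=O | intermediate (not isolated)
8 | O-dibutylboryl aldolate of 9 | O=C(N1[C@@H](Cc2ccccc2)COC1=O)[C@@H](OCc1ccccc1)[C@H](OB(CCCC)CCCC)c1ccc(OCc2ccccc2)c(OCc2ccccc2)c1OCc1ccccc1 | intermediate (not isolated)
9 | (S)-4-benzyl-3-{(2S,3R)-2-(benzyloxy)-3-hydroxy-3-[2,3,4-tris(benzyloxy)phenyl]propanoyl}-1,3-oxazolidin-2-one | O=C(N1[C@@H](Cc2ccccc2)COC1=O)[C@@H](OCc1ccccc1)[C@H](O)c1ccc(OCc2ccccc2)c(OCc2ccccc2)c1OCc1ccccc1 | intermediate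
10 | (1R,2R)-2-(benzyloxy)-1-[2,3,4-tris(benzyloxy)phenyl]propane-1,3-diol | OC[C@@H](OCc1ccccc1)[C@H](O)c1ccc(OCc2ccccc2)c(OCc2ccccc2)c1OCc1ccccc1 | intermediate
11 | (2R,3R)-2-(benzyloxy)-3-hydroxy-3-[2,3,4-tris(benzyloxy)phenyl]propyl 4-methylbenzenesulfonate | Cc1ccc(cc1)S(=O)(=O)OC[C@@H](OCc1ccccc1)[C@H](O)c1ccc(OCc2ccccc2)c(OCc2ccccc2)c1OCc1ccccc1 | intermediate (not isolated)
12 | (1R,2S)-2-(benzyloxy)-3-chloro-1-[2,3,4-tris(benzyloxy)phenyl]propan-1-ol | ClC[C@@H](OCc1ccccc1)[C@H](O)c1ccc(OCc2ccccc2)c(OCc2ccccc2)c1OCc1ccccc1 | intermediate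
13 | 3,5-bis(benzyloxy)phenol | Oc1cc(OCc2ccccc2)cc(OCc2ccccc2)c1 | starting material
14 | 3,5-bis(benzyloxy)-2-bromophenol | Oc1cc(OCc2ccccc2)cc(OCc2ccccc2)c1Br | intermediate
15 | [3,5-bis(benzyloxy)-2-bromophenoxy]trimethylsilane | C[Si](C)(C)Oc1cc(OCc2ccccc2)cc(OCc2ccccc2)c1Br | intermediate (not isolated)
16 | lithium 3,5-bis(benzyloxy)-2-(trimethylsilyl)phenolate | [Li+].[O-]c1cc(OCc2ccccc2)cc(OCc2ccccc2)c1[Si](C)(C)C | intermediate (not isolated)
17 | 3,5-bis(benzyloxy)-2-(trimethylsilyl)phenyl trifluoromethanesulfonate | C[Si](C)(C)c1c(OS(=O)(=O)C(F)(F)F)cc(OCc2ccccc2)cc1OCc1ccccc1 | intermediate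
18 | sodium (1R,2S)-2-(benzyloxy)-3-chloro-1-[2,3,4-tris(benzyloxy)phenyl]propan-1-olate | ClC[C@@H](OCc1ccccc1)[C@H]([O-])c1ccc(OCc2ccccc2)c(OCc2ccccc2)c1OCc1ccccc1.[Na+] | intermediate (not isolated)
19 | 3,5-bis(benzyloxy)benzyne (3,5-bis(benzyloxy)-1,2-didehydrobenzene) | O(Cc1ccccc1)C1=CC(OCc2ccccc2)=CC#C1 | intermediate (not isolated)
20 | sodium 2,4-bis(benzyloxy)-6-{(1R,2S)-2-(benzyloxy)-3-chloro-1-[2,3,4-tris(benzyloxy)phenyl]propoxy}phenide | ClC[C@@H](OCc1ccccc1)[C@H](Oc1cc(OCc2ccccc2)cc(OCc2ccccc2)[c-]1)c1ccc(OCc2ccccc2)c(OCc2ccccc2)c1OCc1ccccc1.[Na+] | intermediate (not isolated)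
21 | (2R,3R)-3,5,7-tris(benzyloxy)-2-[2,3,4-tris(benzyloxy)phenyl]-3,4-dihydro-2H-chromene | C(c1ccccc1)Oc1ccc([C@H]2Oc3cc(OCc4ccccc4)cc(OCc4ccccc4)c3C[C@H]2OCc2ccccc2)c(OCc2ccccc2)c1OCc1ccccc1 | intermediate
22 | (2R,3R)-2-(2,3,4-trihydroxyphenyl)-3,4-dihydro-2H-chromene-3,5,7-triol | Oc1ccc([C@H]2Oc3cc(O)cc(O)c3C[C@H]2O)c(O)c1O | intermediate
23 | (−)-epicatechin 3-O-gallate | O=C(O[C@@H]1Cc2c(O)cc(O)cc2O[C@@H]1c1ccc(O)c(O)c1)c1cc(O)c(O)c(O)c1 | starting material
24 | ring-B ortho-quinone of 23 | O=C(O[C@@H]1Cc2c(O)cc(O)cc2O[C@@H]1C1=CC(=O)C(=O)C=C1)c1cc(O)c(O)c(O)c1 | intermediate (not isolated)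
25 | (2R,3R)-5,7-dihydroxy-2-{3,4,6-trihydroxy-5-oxo-7-[(2R,3R)-3,5,7-trihydroxy-3,4-dihydro-2H-chromen-2-yl]-5H-benzo[7]annulen-1-yl}-3,4-dihydro-2H-chromen-3-yl 3,4,5-trihydroxybenzoate | O=C(O[C@@H]1Cc2c(O)cc(O)cc2O[C@@H]1c1cc(O)c(O)c2c(=O)c(O)c([C@H]3Oc4cc(O)cc(O)c4C[C@H]3O)ccc12)c1cc(O)c(O)c(O)c1 | target

**Step count**

Total: 10 steps. Longest linear sequence: 7 steps (steps 1, 3, 4, 5, 8, 9, 10).

**Steps most likely to fail**

Step 8 (proposed new method). The aryl anion may be protonated before it closes ring C, which would give the open-chain aryl ether. The alkoxide may also be lost by oxetane formation or by attack on silicon or sulfur of the aryne precursor before it meets the aryne. The fallback sets out from 12 and 14 and comes back at 21, making the two bonds one after the other by known reactions. Alcohol 12 is oxidised with Dess–Martin periodinane (NaHCO3, CH2Cl2, 0 °C) to (S)-2-(benzyloxy)-3-chloro-1-[2,3,4-tris(benzyloxy)phenyl]propan-1-one F1. Chelation-controlled reduction with Zn(BH4)2 (Et2O, −30 °C, Cram chelate through the α-benzyloxy group) should give the anti alcohol (1S,2S)-2-(benzyloxy)-3-chloro-1-[2,3,4-tris(benzyloxy)phenyl]propan-1-ol F2. Mitsunobu etherification of F2 with bromophenol 14 (PPh3, DIAD, toluene, 0 °C, inversion at C1) should give 1,5-bis(benzyloxy)-2-bromo-3-{(1R,2S)-2-(benzyloxy)-3-chloro-1-[2,3,4-tris(benzyloxy)phenyl]propoxy}benzene F3. Parham cyclisation of F3 (t-BuLi, 2 equiv, THF, −78 → 20 °C; bromine–lithium exchange, then 6-exo-tet displacement of chloride) closes ring C to 21.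

Step 10. Oxidation may be unselective: the pyrogallol ring of 22 can be consumed by direct oxidation and by redox exchange with the quinone, leading to homo-coupling, and the galloyl ring of 23 can compete as a second pyrogallol nucleophile and oxidation site. The fallback sets out from 22 and comes back at 25; partner 23 is replaced by a galloyl-masked analogue built from commercial (−)-epicatechin. Its four phenols are silylated (TBSCl, imidazole, DMF) to 5,7,3',4'-tetrakis-O-(tert-butyldimethylsilyl)-(−)-epicatechin F4. The 3-hydroxyl is esterified with 3,4,5-tris(benzyloxy)benzoic acid (EDC·HCl, DMAP, CH2Cl2) to the 3-O-[3,4,5-tris(benzyloxy)benzoate] of F4, F5. Desilylation (TBAF, AcOH, THF, 0 °C) gives (−)-epicatechin 3-O-[3,4,5-tris(benzyloxy)benzoate] F6, whose only oxidisable ring is the catechol. F6 and 22 are coupled under the conditions of step 10 (more acetone for solubility) to the tris(benzyl ether) of 25 on the galloyl ring F7. Brief hydrogenolysis (H2, Pd/C, THF/MeOH) then gives 25.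

Step 6. Electrophilic bromination may be poorly regioselective (attack between the two benzyloxy groups) or go on to polybromination. The fallback sets out from 13 and comes back at 17, replacing halogenation by directed ortho-metalation. Phenol 13 and isopropyl isocyanate (Et3N, CH2Cl2) give 3,5-bis(benzyloxy)phenyl N-(propan-2-yl)carbamate F8. N-Silylation in the flask (TMSOTf, TMEDA), ortho-lithiation between the carbamate and a benzyloxy group (n-BuLi, TMEDA, Et2O, −78 °C) and quenching with TMSCl give 3,5-bis(benzyloxy)-2-(trimethylsilyl)phenyl N-(propan-2-yl)carbamate F9. Carbamate cleavage (DBU, Et2NH, MeCN, 40 °C) gives 3,5-bis(benzyloxy)-2-(trimethylsilyl)phenol F10, which is triflated (Tf2O, pyridine, CH2Cl2, 0 °C) to 17.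

**Further compounds**

F1 | step 8 | (S)-2-(benzyloxy)-3-chloro-1-[2,3,4-tris(benzyloxy)phenyl]propan-1-one | ClC[C@@H](OCc1ccccc1)C(=O)c1ccc(OCc2ccccc2)c(OCc2ccccc2)c1OCc1ccccc1
F2 | step 8 | (1S,2S)-2-(benzyloxy)-3-chloro-1-[2,3,4-tris(benzyloxy)phenyl]propan-1-ol | ClC[C@@H](OCc1ccccc1)[C@@H](O)c1ccc(OCc2ccccc2)c(OCc2ccccc2)c1OCc1ccccc1
F3 | step 8 | 1,5-bis(benzyloxy)-2-bromo-3-{(1R,2S)-2-(benzyloxy)-3-chloro-1-[2,3,4-tris(benzyloxy)phenyl]propoxy}benzene | ClC[C@@H](OCc1ccccc1)[C@H](Oc1cc(OCc2ccccc2)cc(OCc2ccccc2)c1Br)c1ccc(OCc2ccccc2)c(OCc2ccccc2)c1OCc1ccccc1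
F4 | step 10 | 5,7,3',4'-tetrakis-O-(tert-butyldimethylsilyl)-(−)-epicatechin | O[C@@H]1Cc2c(O[Si](C)(C)C(C)(C)C)cc(O[Si](C)(C)C(C)(C)C)cc2O[C@@H]1c1ccc(O[Si](C)(C)C(C)(C)C)c(O[Si](C)(C)C(C)(C)C)c1
F5 | step 10 | 5,7,3',4'-tetrakis-O-(tert-butyldimethylsilyl)-(−)-epicatechin 3-O-[3,4,5-tris(benzyloxy)benzoate] | O=C(O[C@@H]1Cc2c(O[Si](C)(C)C(C)(C)C)cc(O[Si](C)(C)C(C)(C)C)cc2O[C@@H]1c1ccc(O[Si](C)(C)C(C)(C)C)c(O[Si](C)(C)C(C)(C)C)c1)c1cc(OCc2ccccc2)c(OCc2ccccc2)c(OCc2ccccc2)c1
F6 | step 10 | (−)-epicatechin 3-O-[3,4,5-tris(benzyloxy)benzoate] | O=C(O[C@@H]1Cc2c(O)cc(O)cc2O[C@@H]1c1ccc(O)c(O)c1)c1cc(OCc2ccccc2)c(OCc2ccccc2)c(OCc2ccccc2)c1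
F7 | step 10 | (2R,3R)-5,7-dihydroxy-2-{3,4,6-trihydroxy-5-oxo-7-[(2R,3R)-3,5,7-trihydroxy-3,4-dihydro-2H-chromen-2-yl]-5H-benzo[7]annulen-1-yl}-3,4-dihydro-2H-chromen-3-yl 3,4,5-tris(benzyloxy)benzoate | O=C(O[C@@H]1Cc2c(O)cc(O)cc2O[C@@H]1c1cc(O)c(O)c2c(=O)c(O)c([C@H]3Oc4cc(O)cc(O)c4C[C@H]3O)ccc12)c1cc(OCc2ccccc2)c(OCc2ccccc2)c(OCc2ccccc2)c1
F8 | step 6 | 3,5-bis(benzyloxy)phenyl N-(propan-2-yl)carbamate | CC(C)NC(=O)Oc1cc(OCc2ccccc2)cc(OCc2ccccc2)c1
F9 | step 6 | 3,5-bis(benzyloxy)-2-(trimethylsilyl)phenyl N-(propan-2-yl)carbamate | CC(C)NC(=O)Oc1cc(OCc2ccccc2)cc(OCc2ccccc2)c1[Si](C)(C)C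
F10 | step 6 | 3,5-bis(benzyloxy)-2-(trimethylsilyl)phenol | Oc1cc(OCc2ccccc2)cc(OCc2ccccc2)c1[Si](C)(C)C
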